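The constants are those of an exercise; the result is computed.

We cannot read the target of this flask off the solubility, 0.56 M: what dissolves leaves again by 4 steps.

    starting material ⇌ target (K1 = 0.58, k1 = 0.87 h⁻¹)
    starting material ⇌ isomer of the product (K2 = 2.5, k2 = 0.33 h⁻¹)
    starting material ⇌ third isomer (K3 = 1.5, k3 = 0.52 h⁻¹)
    solid substrate ⇌ starting material, rate k4*(cs4 - [starting material]) while solid is left; crystals form when [starting material] > cs4 (cs4 = 0.56 M, k4 = 1.4 h⁻¹)
    starting material ⇌ dormant form (K5 = 0.46, k5 = 0.97 h⁻¹)

solid substrate 1.0 M; time 2.0 h

1. the target standing at 2.0 h, as a percentage of the solid substrate charged
2. concentration of starting material in solution at 2.0 h, in percent of saturation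

- solid substrate is a solid; its amount is given per volume of the solution
- at the start none of the solid substrate is in solution
- starting material means what is dissolved; the solid is not counted in it
- run time (flask): 2.0 h

The passage into the dormant form is quick. Its relaxation half-life of 0.225 h is short against the run of 2.0 h and shorter than the 0.800 h of the third isomer's step. So we treat it as a pre-equilibrium. Write S for dissolved starting material and D for the dormant form, and let the pool be S + D. With D at 0.46 times S, the free share f, meaning S divided by the pool, is 68.5%.

Dissolving feeds the pool at 1.4 h⁻¹ times the gap between solubility and S. The steps to target and the two isomers drain it at 1.72 h⁻¹ times S, before any return is counted. Feed equals drain at S = 0.251 M, which is 44.9% of saturation. S being f times the pool, the pool nears that level with a half-life of 0.324 h, shorter than the run. So we hold S at that level.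

At that level dissolving takes 0.864 M, less than the charge, so in this reckoning solid lasts through the run. The target climbs towards 0.58 times S and reaches 13.8% of the charge. We have dropped the returns from the two isomers and, in the level of S, from the target; they add to the pool, so we expect both figures to come out low.

The forecast gave y = 15.4% (14.6% to 16.2%) and sat = 57.4% (55% to 60%), noting that “some solid remains and the dissolution law holds throughout”.

The simulation gives y = 15.4% and sat = 57.6%, so our figures stand 1.6 percentage points and 13 points lower. In this flask dissolving ran for the whole 2.0 h while solid was there, with a net turnover of 92.6% of the charge, its midpoint at 0.811 h, and 7.36% of the charge still solid at the end. Meanwhile the free share went from 91.4% at 0.200 h down to 71.0% at 2.00 h, against the reckoned 68.5%. In the same flask read at 8.0 h, with solid at 0%, the free share stands at 68.2%.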